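**Retrosynthetic overview**
1. Target 24 comes from the tris-MOM flavanone 23 by removal of three MOM acetals. Rings A and B are bought as benzene rings, and ring C (the pyranone) is the only ring formed, last.
2. Ring C of 23 is cut at both of its bonds to ring A (O1–C8a and C4–C4a). This gives aryne 21, released from 2-silylaryl triflate 14, and the (S)-β-silyloxy ester 19, which brings C2 in preformed.
3. Enabling feature: C8a and C4a are neighbouring carbons of ring A that carry the ring-C oxygen O1 and the acyl carbon C4 (an ortho-acyl aryl ether). The C5 oxygen next to C4a polarises the C4a≡C8a aryne so that O1 adds at C8a. The C6 geranyl group lies between two like oxygens, so phenol 7 is mirror-symmetric and gives one aryne precursor only.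
4. 14 comes from resorcinol by MOM protection, ortho-metalation/geranylation, C–H borylation/oxidation para to the geranyl group, carbamate-directed silylation and triflation.
5. 19 comes from acetosyringone by MOM protection, Claisen condensation, asymmetric transfer hydrogenation and O-silylation.

Key step: step 11

Remark: the target is read as the (2S)-flavanone with an (E)-geranyl group at C6. Flavanone numbering (O1, C2, C3, C4, C4a, C5–C8, C8a) is used; "geranyl" means (2E)-3,7-dimethylocta-2,6-dien-1-yl and MOM means methoxymethyl.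

**Route**

Step 1
Reactants: 1 resorcinol
Product: 2 1,3-bis(methoxymethoxy)benzene
Conditions: NaH, MOMCl, DMF, 0 °C → rt
Reagents that add atoms: chloromethyl methyl ether (MOMCl), COCCl
Why: Williamson-type O-alkylation of the bis-phenoxide by the reactive α-chloro ether should protect both hydroxyls as MOM acetals, which later serve as ortho-directing groups.

Step 2
Reactants: 2 1,3-bis(methoxymethoxy)benzene; 3 geranyl bromide
Product: 5 2-[(2E)-3,7-dimethylocta-2,6-dien-1-yl]-1,3-bis(methoxymethoxy)benzene, via aryllithium 4 (not isolated)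
Conditions: n-BuLi, THF, 0 °C → rt; CuBr·SMe2 (10 mol%), geranyl bromide, −78 °C → rt
Reagents that add atoms: none
Why: Directed ortho-metalation takes place at the C–H flanked by both OMOM groups, and copper-catalysed SN2 allylation of the aryllithium with geranyl bromide should install the chain at the α-carbon with the (E)-alkene unchanged.

Step 3
Reactants: 5 2-[(2E)-3,7-dimethylocta-2,6-dien-1-yl]-1,3-bis(methoxymethoxy)benzene
Product: 7 4-[(2E)-3,7-dimethylocta-2,6-dien-1-yl]-3,5-bis(methoxymethoxy)phenol, via arylboronate 6 (not isolated)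
Conditions: [Ir(OMe)(cod)]2 (1.5 mol%), dtbpy (3 mol%), B2pin2, THF, 60 °C; then 30% aq H2O2, aq NaOH, 0 °C
Reagents that add atoms: hydrogen peroxide, OO
Why: Iridium-catalysed arene C–H borylation is governed by sterics, so boron should enter only at the one ring C–H without an ortho substituent (para to the geranyl group) while the trisubstituted alkenes are left alone, and alkaline peroxide then oxidises C–B to C–OH at the same position without epoxidising unactivated alkenes.

Step 4
Reactants: 7 4-[(2E)-3,7-dimethylocta-2,6-dien-1-yl]-3,5-bis(methoxymethoxy)phenol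
Product: 8 4-geranyl-3,5-bis(methoxymethoxy)phenyl N-isopropylcarbamate
Conditions: i-PrNCO, Et3N (cat.), CH2Cl2, rt
Reagents that add atoms: isopropyl isocyanate, CC(C)N=C=O
Why: Base-catalysed addition of the phenol to the isocyanate should give the N-monoalkyl carbamate, a strong ortho-directing group that can later be cleaved under mild conditions.

Step 5
Reactants: 8 4-geranyl-3,5-bis(methoxymethoxy)phenyl N-isopropylcarbamate
Product: 12 4-geranyl-3,5-bis(methoxymethoxy)-2-(trimethylsilyl)phenyl N-isopropylcarbamate, via N-silyl carbamate 9 (not isolated), via ortho-lithiated N-silyl carbamate 10 (not isolated), via C,N-bis(trimethylsilyl) carbamate 11 (not isolated)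
Conditions: TMSOTf (1.05 equiv), TMEDA, Et2O, 0 °C → rt; n-BuLi (2.2 equiv), TMEDA, −78 °C; TMSCl, −78 °C → rt; sat. aq NH4Cl–MeOH
Reagents that add atoms: chlorotrimethylsilane, C[Si](C)(C)Cl
Why: Directed ortho-metalation of an in situ N-silylated N-monoalkyl carbamate: the carbamate and the flanking OMOM group together direct n-BuLi to the only kind of ring C–H left (the two are equivalent by symmetry), the aryllithium is silylated at −78 °C before anionic ortho-Fries migration can set in, and the labile N–Si bond is hydrolysed on work-up.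

Step 6
Reactants: 12 4-geranyl-3,5-bis(methoxymethoxy)-2-(trimethylsilyl)phenyl N-isopropylcarbamate
Product: 14 4-geranyl-3,5-bis(methoxymethoxy)-2-(trimethylsilyl)phenyl trifluoromethanesulfonate, via 2-silylphenol 13 (not isolated)
Conditions: Et2NH, DBU, MeCN, 40 °C; then PhNTf2, rt
Reagents that add atoms: N-phenylbis(trifluoromethanesulfonimide), O=S(=O)(N(c1ccccc1)S(=O)(=O)C(F)(F)F)C(F)(F)F
Why: The N–H carbamate is cleaved by base-induced E1cB loss of isopropyl isocyanate (trapped by Et2NH as a urea), and the phenoxide released is triflated in the same flask to give the 2-(trimethylsilyl)aryl triflate needed for fluoride-induced aryne generation.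

Step 7
Reactants: 15 acetosyringone
Product: 16 1-[3,5-dimethoxy-4-(methoxymethoxy)phenyl]ethanone
Conditions: NaH, MOMCl, DMF, 0 °C → rt
Reagents that add atoms: chloromethyl methyl ether (MOMCl), COCCl
Why: O-alkylation of the acidic para-acyl phenoxide with MOMCl should mask the only hydroxyl of ring B with the same acetal used on ring A, so that one final operation frees all three phenols.

Step 8
Reactants: 16 1-[3,5-dimethoxy-4-(methoxymethoxy)phenyl]ethanone
Product: 17 methyl 3-[3,5-dimethoxy-4-(methoxymethoxy)phenyl]-3-oxopropanoate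
Conditions: NaH, (MeO)2CO, THF, reflux; AcOH quench
Reagents that add atoms: dimethyl carbonate, COC(=O)OC
Why: Crossed Claisen condensation of the methyl ketone enolate with dimethyl carbonate is driven to completion by deprotonation of the β-keto ester formed.

Step 9
Reactants: 17 methyl 3-[3,5-dimethoxy-4-(methoxymethoxy)phenyl]-3-oxopropanoate
Product: 18 methyl (3S)-3-[3,5-dimethoxy-4-(methoxymethoxy)phenyl]-3-hydroxypropanoate
Conditions: RuCl(p-cymene)[(S,S)-TsDPEN] (1 mol%), HCO2H–Et3N (5:2), EtOAc, 35 °C
Reagents that add atoms: none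
Why: Noyori–Ikariya asymmetric transfer hydrogenation delivers hydride and proton through the outer-sphere six-membered transition state with the aryl group under the η6-arene, so the (S,S) catalyst should set the (S) carbinol center with the same facial sense as for aryl methyl ketones, the CH2CO2Me arm taking the place of methyl.

Step 10
Reactants: 18 methyl (3S)-3-[3,5-dimethoxy-4-(methoxymethoxy)phenyl]-3-hydroxypropanoate
Product: 19 methyl (3S)-3-[3,5-dimethoxy-4-(methoxymethoxy)phenyl]-3-[(trimethylsilyl)oxy]propanoate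
Conditions: TMSCl, imidazole, CH2Cl2, 0 °C; non-aqueous work-up
Reagents that add atoms: chlorotrimethylsilane, C[Si](C)(C)Cl
Why: O-silylation without touching the stereocenter turns the alcohol into a latent alkoxide that fluoride can unmask with no proton left in the flask.

Step 11
Reactants: 14 4-geranyl-3,5-bis(methoxymethoxy)-2-(trimethylsilyl)phenyl trifluoromethanesulfonate (1.0 equiv); 19 methyl (3S)-3-[3,5-dimethoxy-4-(methoxymethoxy)phenyl]-3-[(trimethylsilyl)oxy]propanoate (1.2 equiv)
Product: 23 (2S)-2-[3,5-dimethoxy-4-(methoxymethoxy)phenyl]-6-geranyl-5,7-bis(methoxymethoxy)chroman-4-one, via potassium alkoxide 20 (not isolated), via aryne 21 (not isolated), via aryl anion adduct 22 (not isolated)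
Conditions: KF, 18-crown-6, THF, −20 °C → rt; pH 7 phosphate buffer
Reagents that add atoms: none
Why: Proposed new method: fluoride strips the O–SiMe3 group of 19 to the proton-free alkoxide 20 and triggers 1,2-elimination of 14 to aryne 21; 20 adds to the aryne carbon remote from the C5 OMOM group (the future C8a), the aryl anion 22 formed at C4a attacks the methyl ester, and the methoxide expelled is removed as MeOSiMe3 by desilylating the next molecule of 19, so no free base builds up. The closest known reaction type is the fluoride-mediated annulation of arynes with methyl salicylates to xanthones (phenoxide addition, then intramolecular acyl substitution by the aryl anion), together with aryne insertion into the C–O bond of carboxylic acids; what is new is an aliphatic, stereodefined β-silyloxy ester as the partner. Ring C, the only ring closed, forms by 6-exo-trig attack of the C4a anion on the ester carbonyl after intermolecular O1–C8a bond formation. No stereocenter is created: C2 comes from 19 and none of its four bonds is broken, so the (S) configuration should be carried through unchanged. The step needs O-attack at C8a and not C4a, which the inductive polarisation of the 3-alkoxyaryne by the OMOM oxygen next to C4a secures, and acylation of the aryl anion in preference to protonation, which the silyl mask (no O–H in the flask) and the aprotic ether solvent secure. Low temperature and a neutral quench guard C2 against retro-oxa-Michael opening of ring C.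

Step 12
Reactants: 23 (2S)-2-[3,5-dimethoxy-4-(methoxymethoxy)phenyl]-6-geranyl-5,7-bis(methoxymethoxy)chroman-4-one
Product: 24 (2S)-6-[(2E)-3,7-dimethylocta-2,6-dien-1-yl]-5,7-dihydroxy-2-(4-hydroxy-3,5-dimethoxyphenyl)-2,3-dihydro-4H-chromen-4-one
Conditions: 3 M aq HCl, MeOH, 45 °C
Reagents that add atoms: none
Why: Acid-catalysed acetal exchange with methanol removes the three MOM groups as dimethoxymethane under conditions mild enough that C2 (no bond to it is touched) and the geranyl chain should survive, a deprotection with close precedent on prenylated and geranylated flavanones.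

**Compound list**
1 | resorcinol (benzene-1,3-diol) | Oc1cccc(O)c1 | starting material
2 | 1,3-bis(methoxymethoxy)benzene | COCOc1cccc(OCOC)c1 | intermediate
3 | geranyl bromide, (2E)-1-bromo-3,7-dimethylocta-2,6-diene | BrC/C=C(\C)CCC=C(C)C | starting material
4 | [2,6-bis(methoxymethoxy)phenyl]lithium | [Li]c1c(OCOC)cccc1OCOC | intermediate
5 | 2-[(2E)-3,7-dimethylocta-2,6-dien-1-yl]-1,3-bis(methoxymethoxy)benzene | COCOc1cccc(OCOC)c1C/C=C(\C)CCC=C(C)C | intermediate
6 | 2-{4-[(2E)-3,7-dimethylocta-2,6-dien-1-yl]-3,5-bis(methoxymethoxy)phenyl}-4,4,5,5-tetramethyl-1,3,2-dioxaborolane | COCOc1cc(B2OC(C)(C)C(C)(C)O2)cc(OCOC)c1C/C=C(\C)CCC=C(C)C | intermediate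
7 | 4-[(2E)-3,7-dimethylocta-2,6-dien-1-yl]-3,5-bis(methoxymethoxy)phenol | COCOc1cc(O)cc(OCOC)c1C/C=C(\C)CCC=C(C)C | intermediate
8 | 4-[(2E)-3,7-dimethylocta-2,6-dien-1-yl]-3,5-bis(methoxymethoxy)phenyl N-isopropylcarbamate | COCOc1cc(OC(=O)NC(C)C)cc(OCOC)c1C/C=C(\C)CCC=C(C)C | intermediate
9 | N-(trimethylsilyl) derivative of carbamate 8 | COCOc1cc(OC(=O)N(C(C)C)[Si](C)(C)C)cc(OCOC)c1C/C=C(\C)CCC=C(C)C | intermediate
10 | 2-lithio derivative of N-silyl carbamate 9 | COCOc1cc(OC(=O)N(C(C)C)[Si](C)(C)C)c([Li])c(OCOC)c1C/C=C(\C)CCC=C(C)C | intermediate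
11 | 4-geranyl-3,5-bis(methoxymethoxy)-2-(trimethylsilyl)phenyl N-isopropyl-N-(trimethylsilyl)carbamate | COCOc1cc(OC(=O)N(C(C)C)[Si](C)(C)C)c([Si](C)(C)C)c(OCOC)c1C/C=C(\C)CCC=C(C)C | intermediate
12 | 4-[(2E)-3,7-dimethylocta-2,6-dien-1-yl]-3,5-bis(methoxymethoxy)-2-(trimethylsilyl)phenyl N-isopropylcarbamate | COCOc1cc(OC(=O)NC(C)C)c([Si](C)(C)C)c(OCOC)c1C/C=C(\C)CCC=C(C)C | intermediate
13 | 4-[(2E)-3,7-dimethylocta-2,6-dien-1-yl]-3,5-bis(methoxymethoxy)-2-(trimethylsilyl)phenol (present as its DBU salt) | COCOc1cc(O)c([Si](C)(C)C)c(OCOC)c1C/C=C(\C)CCC=C(C)C | intermediate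
14 | 4-[(2E)-3,7-dimethylocta-2,6-dien-1-yl]-3,5-bis(methoxymethoxy)-2-(trimethylsilyl)phenyl trifluoromethanesulfonate | COCOc1cc(OS(=O)(=O)C(F)(F)F)c([Si](C)(C)C)c(OCOC)c1C/C=C(\C)CCC=C(C)C | intermediate
15 | acetosyringone, 1-(4-hydroxy-3,5-dimethoxyphenyl)ethanone | CC(=O)c1cc(OC)c(O)c(OC)c1 | starting material
16 | 1-[3,5-dimethoxy-4-(methoxymethoxy)phenyl]ethanone | CC(=O)c1cc(OC)c(OCOC)c(OC)c1 | intermediate
17 | methyl 3-[3,5-dimethoxy-4-(methoxymethoxy)phenyl]-3-oxopropanoate | COC(=O)CC(=O)c1cc(OC)c(OCOC)c(OC)c1 | intermediate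
18 | methyl (3S)-3-[3,5-dimethoxy-4-(methoxymethoxy)phenyl]-3-hydroxypropanoate | COC(=O)C[C@H](O)c1cc(OC)c(OCOC)c(OC)c1 | intermediate
19 | methyl (3S)-3-[3,5-dimethoxy-4-(methoxymethoxy)phenyl]-3-[(trimethylsilyl)oxy]propanoate | COC(=O)C[C@H](O[Si](C)(C)C)c1cc(OC)c(OCOC)c(OC)c1 | intermediate
20 | potassium (1S)-1-[3,5-dimethoxy-4-(methoxymethoxy)phenyl]-3-methoxy-3-oxopropan-1-olate | COC(=O)C[C@H]([O-])c1cc(OC)c(OCOC)c(OC)c1.[K+] | intermediate
21 | 4-[(2E)-3,7-dimethylocta-2,6-dien-1-yl]-3,5-bis(methoxymethoxy)benzyne (1,2-didehydrobenzene) | COCOC1=CC#CC(OCOC)=C1C/C=C(\C)CCC=C(C)C | intermediate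
22 | aryl-potassium adduct: methyl (3S)-3-[3,5-dimethoxy-4-(methoxymethoxy)phenyl]-3-[4-geranyl-3,5-bis(methoxymethoxy)-2-potassiophenoxy]propanoate | COC(=O)C[C@H](Oc1cc(OCOC)c(C/C=C(\C)CCC=C(C)C)c(OCOC)c1[K])c1cc(OC)c(OCOC)c(OC)c1 | intermediate
23 | (2S)-2-[3,5-dimethoxy-4-(methoxymethoxy)phenyl]-6-[(2E)-3,7-dimethylocta-2,6-dien-1-yl]-5,7-bis(methoxymethoxy)-2,3-dihydro-4H-chromen-4-one | COc1cc([C@@H]2CC(=O)c3c(cc(OCOC)c(C/C=C(\C)CCC=C(C)C)c3OCOC)O2)cc(OC)c1OCOC | intermediate
24 | (2S)-6-[(2E)-3,7-dimethylocta-2,6-dien-1-yl]-5,7-dihydroxy-2-(4-hydroxy-3,5-dimethoxyphenyl)-2,3-dihydro-4H-chromen-4-one | COc1cc([C@@H]2CC(=O)c3c(cc(O)c(C/C=C(\C)CCC=C(C)C)c3O)O2)cc(OC)c1O | target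

**Step count and risks**
Total step count: 12. Longest linear sequence: 8 (steps 1–6, 11, 12).

Steps most likely to fail:

1. Step 11 (proposed new method). What may go wrong: the aryl anion may be protonated (by traces of water or by the ester α-CH2) before it acylates, so that only O-arylation occurs. The configuration at C2 may erode through reversible aldol cleavage of the alkoxide or through base-induced retro-oxa-Michael opening of ring C after closure. The aryne may also be consumed by methoxide or by an ene reaction with the geranyl alkenes. Fallback with known chemistry, setting out from 14 and returning at 23: commercial sinapic acid is bis-methoxymethylated (NaH, MOMCl, DMF) to methoxymethyl (E)-3-[3,5-dimethoxy-4-(methoxymethoxy)phenyl]prop-2-enoate F1 and saponified (LiOH, THF–H2O) to (E)-3-[3,5-dimethoxy-4-(methoxymethoxy)phenyl]prop-2-enoic acid F2. Heating 14 with F2 and CsF in THF in a sealed vessel is the known aryne insertion into the C–O bond of a carboxylic acid (carboxylate addition at the carbon remote from OMOM, then acyl shift from O to C) and should give the 2'-hydroxychalcone F3. F3 should close by oxa-Michael addition under the same conditions (or with NaOAc in EtOH) to the racemic tris-MOM flavanone F4. Kinetic resolution by transfer hydrogenation with RuCl(p-cymene)[(R,R)-TsDPEN] in HCO2H–Et3N should reduce the (2R)-enantiomer faster, to the cis-(2R,4R)-flavan-4-ol F5, and leave (2S)-flavanone 23, which is separated by chromatography and enters step 12.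

2. Step 3. What may go wrong: hydroboration or vinylic borylation of the two geranyl alkenes may compete with arene C–H borylation, or the arene may convert too slowly to outrun these paths. Fallback, setting out from 2 and returning at 7, with the oxygen installed before the alkenes are present: 2 is borylated with the same iridium catalyst at its only unhindered C–H to 2-[3,5-bis(methoxymethoxy)phenyl]-4,4,5,5-tetramethyl-1,3,2-dioxaborolane F6 and oxidised (H2O2, NaOH) to 3,5-bis(methoxymethoxy)phenol F7. Silylation (TIPSCl, imidazole, DMF) gives [3,5-bis(methoxymethoxy)phenoxy]tri(propan-2-yl)silane F8. n-BuLi in THF at 0 °C lithiates between the two OMOM groups (the bulky silyl ether does not direct) to the 4-lithio derivative F9, which CuBr·SMe2 and geranyl bromide 3 convert to the 4-geranyl silyl ether F10. TBAF in THF then frees phenol 7.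

3. Step 5. What may go wrong: the silyl triflate–amine pair may activate and cleave the MOM acetals during N-silylation, n-BuLi may deprotonate the doubly activated ArCH2–CH= position in competition with the ring, and the carbamoyl group may migrate (anionic ortho-Fries) if the aryllithium warms. Fallback, setting out from 7 and returning at 14, with halogen–metal exchange and retro-Brook rearrangement in place of carbamate-directed metalation: 7 is brominated ortho to the hydroxyl (NBS, cat. i-Pr2NH, CH2Cl2, −78 °C; the phloroglucinol-type ring is far more nucleophilic than the alkenes) to 2-bromo-4-geranyl-3,5-bis(methoxymethoxy)phenol F11. HMDS (THF, 60 °C) gives [2-bromo-4-geranyl-3,5-bis(methoxymethoxy)phenoxy]trimethylsilane F12. n-BuLi (THF, −100 °C) effects bromine–lithium exchange and 1,3-O-to-C silyl shift to lithium 4-geranyl-3,5-bis(methoxymethoxy)-2-(trimethylsilyl)phenoxide F13, which Tf2O converts to 14, so that steps 4–6 are bypassed.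

**Further compounds**
F1 | step 11 | methoxymethyl (E)-3-[3,5-dimethoxy-4-(methoxymethoxy)phenyl]prop-2-enoate | COCOC(=O)/C=C/c1cc(OC)c(OCOC)c(OC)c1
F2 | step 11 | (E)-3-[3,5-dimethoxy-4-(methoxymethoxy)phenyl]prop-2-enoic acid | OC(=O)/C=C/c1cc(OC)c(OCOC)c(OC)c1
F3 | step 11 | (E)-1-[3-geranyl-6-hydroxy-2,4-bis(methoxymethoxy)phenyl]-3-[3,5-dimethoxy-4-(methoxymethoxy)phenyl]prop-2-en-1-one | COCOc1cc(O)c(C(=O)/C=C/c2cc(OC)c(OCOC)c(OC)c2)c(OCOC)c1C/C=C(\C)CCC=C(C)C
F4 | step 11 | racemic 2-[3,5-dimethoxy-4-(methoxymethoxy)phenyl]-6-geranyl-5,7-bis(methoxymethoxy)-2,3-dihydro-4H-chromen-4-one | COc1cc(C2CC(=O)c3c(cc(OCOC)c(C/C=C(\C)CCC=C(C)C)c3OCOC)O2)cc(OC)c1OCOC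
F5 | step 11 | (2R,4R)-2-[3,5-dimethoxy-4-(methoxymethoxy)phenyl]-6-geranyl-5,7-bis(methoxymethoxy)chroman-4-ol | COc1cc([C@H]2C[C@@H](O)c3c(cc(OCOC)c(C/C=C(\C)CCC=C(C)C)c3OCOC)O2)cc(OC)c1OCOC
F6 | step 3 | 2-[3,5-bis(methoxymethoxy)phenyl]-4,4,5,5-tetramethyl-1,3,2-dioxaborolane | COCOc1cc(OCOC)cc(B2OC(C)(C)C(C)(C)O2)c1
F7 | step 3 | 3,5-bis(methoxymethoxy)phenol | COCOc1cc(O)cc(OCOC)c1
F8 | step 3 | [3,5-bis(methoxymethoxy)phenoxy]tri(propan-2-yl)silane | COCOc1cc(O[Si](C(C)C)(C(C)C)C(C)C)cc(OCOC)c1
F9 | step 3 | {2,6-bis(methoxymethoxy)-4-[tri(propan-2-yl)silyloxy]phenyl}lithium | COCOc1cc(O[Si](C(C)C)(C(C)C)C(C)C)cc(OCOC)c1[Li]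
F10 | step 3 | {4-[(2E)-3,7-dimethylocta-2,6-dien-1-yl]-3,5-bis(methoxymethoxy)phenoxy}tri(propan-2-yl)silane | COCOc1cc(O[Si](C(C)C)(C(C)C)C(C)C)cc(OCOC)c1C/C=C(\C)CCC=C(C)C
F11 | step 5 | 2-bromo-4-[(2E)-3,7-dimethylocta-2,6-dien-1-yl]-3,5-bis(methoxymethoxy)phenol | COCOc1cc(O)c(Br)c(OCOC)c1C/C=C(\C)CCC=C(C)C
F12 | step 5 | {2-bromo-4-[(2E)-3,7-dimethylocta-2,6-dien-1-yl]-3,5-bis(methoxymethoxy)phenoxy}trimethylsilane | COCOc1cc(O[Si](C)(C)C)c(Br)c(OCOC)c1C/C=C(\C)CCC=C(C)C
F13 | step 5 | lithium 4-[(2E)-3,7-dimethylocta-2,6-dien-1-yl]-3,5-bis(methoxymethoxy)-2-(trimethylsilyl)phenoxide | COCOc1cc([O-])c([Si](C)(C)C)c(OCOC)c1C/C=C(\C)CCC=C(C)C.[Li+]
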